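## Structural features

Atoms are numbered as in kaurane. The target is a 9,10-seco-ent-kaurane built from two halves that meet only at the C7 methylene. One half is a bicyclo[3.2.1]octane (ring C: C8, C9, C11, C12, C13, C14; ring D: C8, C14, C13, C16, C15). The other is a cyclohexane (ring A) cis-fused at C4–C5 to a γ-lactone (C19, O, C6). The bicycle carries the quaternary bridgehead C8 next to the C9 ketone, the C11=C12 enone, the exocyclic C16=C17 methylene and a C15 acetate that points toward the ketone bridge (endo; C15–H faces C14). C8, C13 and C15 form one stereochemical set. C4 (quaternary: CH3 and lactone carbonyl), C5, C6 and C10 (tertiary alcohol trans to C6, methyl cis to C6, C7 trans to C10 on the lactone) form the second set. Because a single CH2 separates the sets, neither can control the other and each must be made in absolute form. Fragile points are the allylic acetate beside the methylene group (ionisation, zerovalent-metal insertion), the enone and a transient α-methylene ketone (conjugate acceptors), and the tertiary alcohol (elimination). The real difficulties are the all-carbon quaternary C8 inside a bridged ring, the congested C5–C6–C7–C8 link, and the C10 carbinol, whose methyl lies on the face a methyl nucleophile would avoid. The key step uses the fact that C8 is both a bridgehead and the α-carbon of the C9 ketone: a C8 radical flanked by C9=O and a one-carbon acyl group (the future C7) maps ring C onto a 6-endo closure at C14 and ring D onto a 5-exo closure of C13 at C16.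

## Logic of the disconnections

34 ⇒ 33. The C11=C12 double bond is removed (C11–H and C12–H restored). The enone is the most electrophilic group of 34 and would not survive hydride, organolithium or fluoride; without it C9 can be masked. The forward dehydrogenation must spare an allylic acetate and a free tertiary alcohol; its regiochemistry is fixed because C8 is quaternary.

33 ⇒ 32 ⇒ 31 ⇒ 30 ⇒ 29 ⇒ 28. The C9 ketal is restored, then the acetyl C–O bond and the C15–H bond are cut, leading through 30 to 29 and its bis-silyl ether 28. This is needed because the key step is expected to place the C15 oxygen exo; passing through 30 lets a hydride set the endo configuration. The cost is three steps; the demands are exo-face hydride delivery to 30 and a C9 carbonyl that stays masked until 31 is acetylated.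

28 ⇒ 13 + 24. The C6–C7 bond and the lactone C6–O bond are cut. C7 is the only atom between the two stereochemical sets, so this cut gives two fragments of similar size, each stereochemically complete. The forward step must join a neopentyl carbanion to a hindered aldehyde and create C6 with C7 trans to C10; the carboxylate that later closes the lactone is used to direct it.

24 ⇒ 22 ⇒ 21 ⇒ 20. Protecting groups aside, the C10–O bond is cut, leaving the C1=C10 alkene of 20. Oxygen is added to an alkene rather than methyl to a ketone, because a nucleophile would approach C10 anti to C6 and give the wrong epimer. The hydration must be Markovnikov and must come from the convex face.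

20 ⇒ 19 ⇒ 17 ⇒ 15 ⇒ 14. The C1=C10 double bond (metathesis), the C4–CH3 bond, the C4–C3 bond and the C5–C10 bond are cut in turn, back to 14, whose acetal carbon is the future C6. Each bond forms next to an existing centre on a five-membered ring, so each new group enters trans to its neighbour; one purchased stereocentre is thereby translated into C5 and C4. The methyl group must be introduced last.

13 ⇒ 12 ⇒ 11 ⇒ 10. The C7–I bond is traced to the ester carbon of 10 and the ketal to the C9 ketone. Keeping the ester carbon as C7 avoids decarboxylation at a bridgehead and needs only reduction and substitution. The ketone must be masked before hydride and organolithium reagents are used.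

10 ⇒ 9. The C8–C14 and C13–C16 bonds are cut, opening rings C and D to an acyclic β-keto ester. Two rings, the quaternary bridgehead and the exocyclic alkene are traded for a chain with one stereocentre. The forward step needs 6-endo then 5-exo-dig radical closure and reliable transfer of chirality from C15 to C8.

9 ⇒ 8 ⇒ 5 + 6. After the alkyne silyl group is restored, the C8–C9 bond is cut (Claisen-type acylation), separating the pentenoyl unit from a β-silyloxy ester. The forward acylation must outrun β-elimination of the enolate.

5 ⇒ 4 ⇒ 1 + 2. The C8–C15 bond is cut (acetate aldol). The only stereocentre of the chain is assigned to a catalytic enantioselective addition to an ynal, which must be highly enantioselective and keep the alkynyl silane.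

## Other disconnections considered

Alternative 1: The cut is C13–C16, made by undoing a 1,2-shift: C16 is returned to C12, so rings C and D become a bicyclo[2.2.2]octane that a Diels–Alder reaction could assemble. Forward, a sulfonate at C13 ionises while the anti-periplanar C12–C16 bond migrates to C13, assisted by the C16=C17 π bond, and loss of H11 from the C12 cation gives the enone. The product A1 has every ring and the C9 enone but no oxygen on C15. In its favour, the shift is stereospecific and the lactone half can be carried from the start. It also creates the enone without a separate dehydrogenation; on this point it is the better plan, since the chosen route needs step 22. Against it here, C15 would have to be oxidised afterwards at an allylic CH2 beside quaternary C8, in competition with the enone, the C10 carbinol and C13–H; a hydroxyl delivered from the open exo face would still need inversion. The cation may also be captured or lose another proton. Both plans give the same bicycle. The cationic shift is more easily diverted than the radical tandem but does not depend on a relay from C15. In step count it would be shorter up to A1 and about equal once C15 is functionalised.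

Alternative 2: The cut is C3–C4 inside ring A, together with the C1–O bond of a six-membered lactone (C19, O, C1, C10, C5, C4). Forward, the lactone is converted into its silyl ketene acetal (LiN(iPr)2, Me3SiCl) and a [3,3] shift through the vinyl group on C1 contracts it to the carbocycle, giving acid A2 with C4, C5, C10 and the C6 ether in place. In its favour, the quaternary centre forms intramolecularly with chirality transfer from C1, the enolate geometry is fixed by the ring, and C10 is set before ring A exists. On control of C4 relative to C5 and C10 it is the equal of, or better than, steps 10 to 13 of the chosen route. Against it here, it offers nothing for rings C and D, which would have to be grown afterwards from the three-carbon chain on C6, so the bridged half with quaternary C8 would be built late and linearly. A2 also keeps a C1=C2 alkene to reduce and a labile tertiary silyl ether. Compared with the chosen plan it is stronger on ring A, comparable in mechanistic reliability (pericyclic against enolate chemistry), and weaker in convergence and total count.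

Alternative 3: The cuts are C8–C9 and C13–C14 of ring C. Forward, an α-methylene aldehyde carrying the complete lactone (C8=C14, CHO = C15) reacts with a 1-silyloxy dienyne (C9 to C13, alkyne = C16 and C17) under a chiral oxazaborolidinium Lewis acid to give cyclohexene A3; ring D would then be closed between C15 and C16. In its favour, it is convergent from the first ring-forming step, a catalyst rather than a neighbouring centre sets quaternary C8, and the 1-oxygenated diene has the right polarity for the C8–C9 bond. A3 already holds the C9 oxygen and the C11=C12 alkene, so no late dehydrogenation is needed; in oxidation-state economy it is the better plan. Against it here, α-substituted enals tend to react through a formyl-exo transition state, so the C8/C13 relationship needed for the later bridge is not assured, and the catalyst must override any bias from the lactone. The silyloxy diene with a conjugated alkyne is sensitive, and ring D needs a second key event (reductive closure of the aldehyde onto the alkyne) that must also fix C15. The chosen plan forms both rings and C8/C13 in one step from a short chain but pays with the C15 inversion and the late enone. The alternative would reach the bicycle in two key steps with a plausibly equal or slightly lower total count.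

Key step: step 5

Assumption (stereochemical relay): in the 6-endo closure the C15–O bond should lie anti to the forming C8–C14 bond with C15–H over the nascent ring, which places the silyloxy group exo in 10; the carbinol is therefore made in the (R) series, and C15 is reset after the coupling (steps 18 and 19).

## Route

Step 1
Reactants: 1 3-(trimethylsilyl)prop-2-ynal; 2 1-methoxy-1-(trimethylsilyloxy)ethene
Product: 4 methyl (3R)-3-hydroxy-5-(trimethylsilyl)pent-4-ynoate, via O-trimethylsilyl aldol adduct 3 (not isolated)
Conditions: Ti(OiPr)4 (2 mol %), 2-(3-bromo-5-tert-butyl-2-hydroxybenzylideneamino)-2'-hydroxy-1,1'-binaphthyl (enantiomer for Re-face addition), 3,5-di-tert-butylsalicylic acid, Et2O, -10 °C; then 1 M HCl, THF, 0 °C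
Reagents that add atoms: none
Why: Catalytic enantioselective Mukaiyama acetate aldol; conjugated ynals are unhindered, non-enolisable acceptors for this titanium Schiff-base catalyst, and Re-face addition should give the (3R) carbinol (C15). Cold dilute acid cleaves only the O–SiMe3 group; the alkynyl silane is kept to block the alkyne C–H in step 3.

Step 2
Reactants: 4 methyl (3R)-3-hydroxy-5-(trimethylsilyl)pent-4-ynoate
Product: 5 methyl (3R)-3-(tert-butyldimethylsilyloxy)-5-(trimethylsilyl)pent-4-ynoate
Conditions: t-BuMe2SiCl, imidazole, DMF, rt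
Reagents that add atoms: tert-butyldimethylsilyl chloride, CC(C)(C)[Si](C)(C)Cl
Why: Standard silylation of a secondary propargylic alcohol; the bulky, non-chelating silyl ether later steers the radical closure and survives enolate, hydride and organolithium chemistry.

Step 3
Reactants: 5 methyl (3R)-3-(tert-butyldimethylsilyloxy)-5-(trimethylsilyl)pent-4-ynoate; 6 pent-4-enoyl chloride
Product: 8 methyl 2-[(1R)-1-(tert-butyldimethylsilyloxy)-3-(trimethylsilyl)prop-2-yn-1-yl]-3-oxohept-6-enoate, via lithium ester enolate 7 (not isolated)
Conditions: LiN(iPr)2 (2.1 equiv), THF, -78 °C; 6, -78 °C; AcOH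
Reagents that add atoms: none
Why: Crossed Claisen acylation: enolate 7 is C-acylated at -78 °C and the second equivalent of base stores the product as its stabilised enolate, which protects it from further acylation and from loss of silanolate. The new C8 centre is epimerisable and of no consequence.

Step 4
Reactants: 8 methyl 2-[(1R)-1-(tert-butyldimethylsilyloxy)-3-(trimethylsilyl)prop-2-yn-1-yl]-3-oxohept-6-enoate
Product: 9 methyl 2-[(1R)-1-(tert-butyldimethylsilyloxy)prop-2-yn-1-yl]-3-oxohept-6-enoate
Conditions: AgNO3 (10 mol %), MeOH/H2O/CH2Cl2, rt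
Reagents that add atoms: none
Why: Silver-catalysed protodesilylation of an alkynylsilane runs under near-neutral conditions, so the β-keto ester is not held as an enolate that could expel the β-silyloxy group, and O-silyl ethers are untouched.

Step 5
Reactants: 9 methyl 2-[(1R)-1-(tert-butyldimethylsilyloxy)prop-2-yn-1-yl]-3-oxohept-6-enoate
Product: 10 methyl (1R,5R,7S)-7-(tert-butyldimethylsilyloxy)-6-methylidene-2-oxobicyclo[3.2.1]octane-1-carboxylate
Conditions: Mn(OAc)3·2H2O (2.2 equiv), degassed EtOH, 50 °C
Reagents that add atoms: none
Why: Trivalent manganese (Mn(OAc)3) enolises and oxidises the 1,3-dicarbonyl unit of 9 to the electrophilic tertiary C8 radical, which adds to the terminal alkene carbon C14; the secondary C13 radical then adds to C16 of the alkyne and the vinyl radical takes hydrogen from ethanol, whose hydroxyethyl radical is oxidised by the second equivalent of Mn(OAc)3. The closest known reaction type is the oxidative tandem cyclisation of 2-propargyl 3-oxohept-6-enoates to 6-methylidenebicyclo[3.2.1]octan-2-ones. Ring C (C8, C9, C11, C12, C13, C14) closes 6-endo-trig, the usual mode when the ketone lies inside the forming ring and the radical carbon is fully substituted; ring D (C8, C14, C13, C16, C15) closes 5-exo-dig. C8 is set in the first closure by C15: in the Felkin–Anh-like arrangement the C15–O bond stands anti to the forming C8–C14 bond, C15–H points over the nascent ring beside C11 and the slim ethynyl group lies beside the ester, so that from (R)-C15 the alkene should attack the face that gives C8 as in the target with the silyloxy group exo. C13 is then fixed by the ring itself, because only an axial propargyl group cis-1,3 to the C13 radical can bridge. The step needs facial selectivity in the first closure (bulky silyloxy group, allylic strain toward C11), 6-endo regioselectivity (α-substituent, ring ketone) and hydrogen transfer to the vinyl radical that is faster than its oxidation (ethanol as solvent). Because C15 is oxidised and reduced later, only the C8/C13 sense of this relay has to be right.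

Step 6
Reactants: 10 methyl (1R,5R,7S)-7-(tert-butyldimethylsilyloxy)-6-methylidene-2-oxobicyclo[3.2.1]octane-1-carboxylate
Product: 11 methyl 7'-(tert-butyldimethylsilyloxy)-6'-methylidenespiro[1,3-dioxolane-2,2'-bicyclo[3.2.1]octane]-1'-carboxylate
Conditions: (Me3SiOCH2)2, Me3SiOTf (10 mol %), CH2Cl2, -78 to -20 °C; pyridine
Reagents that add atoms: 1,2-bis(trimethylsilyloxy)ethane, C[Si](C)(C)OCCO[Si](C)(C)C
Why: Silyl-triflate-catalysed ketalisation with the bis-silyl ether of glycol works at low temperature on hindered ketones and leaves the allylic silyl ether and the methylene group alone. C9 must be masked for steps 7, 16 and 19.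

Step 7
Reactants: 11 methyl 7'-(tert-butyldimethylsilyloxy)-6'-methylidenespiro[1,3-dioxolane-2,2'-bicyclo[3.2.1]octane]-1'-carboxylate
Product: 12 [7'-(tert-butyldimethylsilyloxy)-6'-methylidenespiro[1,3-dioxolane-2,2'-bicyclo[3.2.1]octan]-1'-yl]methanol
Conditions: LiAlH4, THF, 0 °C
Reagents that add atoms: none
Why: Hydride reduction of a neopentyl ester to the primary alcohol; the ester carbon is retained as C7, and ketal, silyl ether and alkene are inert.

Step 8
Reactants: 12 [7'-(tert-butyldimethylsilyloxy)-6'-methylidenespiro[1,3-dioxolane-2,2'-bicyclo[3.2.1]octan]-1'-yl]methanol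
Product: 13 7'-(tert-butyldimethylsilyloxy)-1'-(iodomethyl)-6'-methylidenespiro[1,3-dioxolane-2,2'-bicyclo[3.2.1]octane]
Conditions: I2, PPh3, imidazole, toluene, 80 °C
Reagents that add atoms: iodine, II
Why: Appel-type iodination; substitution at the neopentyl carbon is slow and is driven by heat, and no other hydroxyl is present.

Step 9
Reactants: 14 (5S)-5-[(1S,2R,5S)-2-isopropyl-5-methylcyclohexyloxy]furan-2(5H)-one
Product: 15 (5S)-5-[(1S,2R,5S)-menthyloxy]-4-(prop-1-en-2-yl)oxolan-2-one (4,5-trans)
Conditions: CH2=C(CH3)MgBr (1.5 equiv), CuBr·SMe2 (10 mol %), THF, -78 to -40 °C; aq. NH4Cl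
Reagents that add atoms: isopropenylmagnesium bromide, C=C(C)[Mg]Br
Why: Copper-catalysed conjugate addition of an alkenyl Grignard reagent to a γ-alkoxybutenolide; the menthyloxy group on the acetal carbon (future C6) blocks its own face, so C10 should enter trans to it and set C5.

Step 10
Reactants: 15 (5S)-5-[(1S,2R,5S)-menthyloxy]-4-(prop-1-en-2-yl)oxolan-2-one (4,5-trans)
Product: 17 (5S)-3-(but-3-en-1-yl)-5-[(1S,2R,5S)-menthyloxy]-4-(prop-1-en-2-yl)oxolan-2-one (3,4-trans, 4,5-trans), via lithium lactone enolate 16 (not isolated)
Conditions: LiN(iPr)2, THF, -78 °C; 4-iodobut-1-ene, DMPU, -78 to -30 °C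
Reagents that add atoms: 4-iodobut-1-ene, C=CCCI
Why: Alkylation of a β-substituted butyrolactone enolate occurs anti to the β-substituent, placing the butenyl chain trans to the isopropenyl group. This centre is re-formed in step 11, so only clean monoalkylation matters.

Step 11
Reactants: 17 (5S)-3-(but-3-en-1-yl)-5-[(1S,2R,5S)-menthyloxy]-4-(prop-1-en-2-yl)oxolan-2-one (3,4-trans, 4,5-trans)
Product: 19 (5S)-3-(but-3-en-1-yl)-3-methyl-5-[(1S,2R,5S)-menthyloxy]-4-(prop-1-en-2-yl)oxolan-2-one (butenyl cis to isopropenyl), via lithium lactone enolate 18 (not isolated)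
Conditions: LiN(iPr)2, THF, -78 °C; MeI, -78 to -20 °C
Reagents that add atoms: iodomethane, CI
Why: Second enolate alkylation: iodomethane again approaches anti to the C5 isopropenyl group, so the methyl becomes trans and the butenyl chain cis to it. This sets quaternary C4 with the relative configuration needed for the cis ring fusion.

Step 12
Reactants: 19 (5S)-3-(but-3-en-1-yl)-3-methyl-5-[(1S,2R,5S)-menthyloxy]-4-(prop-1-en-2-yl)oxolan-2-one (butenyl cis to isopropenyl)
Product: 20 (3S)-3-[(1S,2R,5S)-menthyloxy]-4,7a-dimethyl-3a,6,7,7a-tetrahydro-2-benzofuran-1(3H)-one (cis-fused)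
Conditions: second-generation Grubbs catalyst RuCl2(=CHPh)(PCy3)(H2IMes) (5 mol %), CH2Cl2, 40 °C
Reagents that add atoms: none
Why: Ring-closing metathesis of a monosubstituted with a 1,1-disubstituted alkene to a trisubstituted cyclohexene; the two alkenes are cis on adjacent carbons, so ring A closes with the C1=C10 double bond.

Step 13
Reactants: 20 (3S)-3-[(1S,2R,5S)-menthyloxy]-4,7a-dimethyl-3a,6,7,7a-tetrahydro-2-benzofuran-1(3H)-one (cis-fused)
Product: 21 (3S)-4-hydroxy-3-[(1S,2R,5S)-menthyloxy]-4,7a-dimethylhexahydro-2-benzofuran-1(3H)-one (hydroxyl trans to the lactone ring)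
Conditions: Co(acac)2 (20 mol %), PhSiH3, O2 (1 atm), THF, rt
Reagents that add atoms: dioxygen, O=O
Why: Mukaiyama hydration (cobalt-hydride hydrogen-atom transfer, then capture of the tertiary C10 radical by O2) gives the Markovnikov tertiary alcohol. Oxygen should arrive on the convex face, anti to the lactone ring and its axial carbonyl carbon, which puts the hydroxyl trans to C6 and the methyl cis to it.

Step 14
Reactants: 21 (3S)-4-hydroxy-3-[(1S,2R,5S)-menthyloxy]-4,7a-dimethylhexahydro-2-benzofuran-1(3H)-one
Product: 22 3,4-dihydroxy-4,7a-dimethylhexahydro-2-benzofuran-1(3H)-one (lactol of the aldehyde acid, C3 anomers)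
Conditions: 1 M HCl, THF, rt
Reagents that add atoms: water, O
Why: The mixed acyl acetal ionises readily in dilute acid (loss of the carboxylate, then hydrolysis of the hemiacetal), releasing menthol and the lactol form of the aldehyde acid. The tertiary alcohol should not dehydrate under these conditions.

Step 15
Reactants: 22 3,4-dihydroxy-4,7a-dimethylhexahydro-2-benzofuran-1(3H)-one
Product: 24 3-hydroxy-4,7a-dimethyl-4-(triethylsilyloxy)hexahydro-2-benzofuran-1(3H)-one (C3 anomers), via bis(triethylsilyl) derivative 23 (not isolated)
Conditions: Et3SiOTf (2.5 equiv), 2,6-lutidine, CH2Cl2, -78 to 0 °C; then aq. NaHCO3, MeOH, rt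
Reagents that add atoms: triethylsilyl trifluoromethanesulfonate, CC[Si](CC)(CC)OS(=O)(=O)C(F)(F)F
Why: Both hydroxyls are silylated; the silyl derivative of the pseudo-acid is solvolysed on mild basic work-up while the tertiary triethylsilyl ether stays. C10–O is thereby left as a bulky, non-coordinating group for step 16.

Step 16
Reactants: 13 7'-(tert-butyldimethylsilyloxy)-1'-(iodomethyl)-6'-methylidenespiro[1,3-dioxolane-2,2'-bicyclo[3.2.1]octane]; 24 3-hydroxy-4,7a-dimethyl-4-(triethylsilyloxy)hexahydro-2-benzofuran-1(3H)-one
Product: 28 C9 ethylene ketal of 15-epi-15-deacetyl-11,12-dihydro-34 as its 15-O-tert-butyldimethylsilyl 10-O-triethylsilyl ether, via alkyllithium 25 (not isolated), via bromomagnesium aldehyde carboxylate 26 (not isolated), via open hydroxy carboxylate 27 (not isolated)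
Conditions: 24: NaH, THF, 0 °C, then MgBr2·OEt2; 13: t-BuLi (2.1 equiv), Et2O/pentane, -78 °C; combine at -78 °C, warm to -20 °C; 1 M HCl to pH 3, 0 °C
Reagents that add atoms: none
Why: Chelation-controlled addition of a primary alkyllithium to an aldehyde carboxylate followed by lactonisation, the classical route from aldehyde acids to γ-lactones. The magnesium carboxylate holds the C6 carbonyl syn to C4, so the nucleophile should enter anti to C10 and give the C6 configuration of the target (C7 trans to C10). Iodine–lithium exchange at -78 °C tolerates the ketal, the silyl ethers and the 1,1-disubstituted alkene.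

Step 17
Reactants: 28 C9 ethylene ketal of 15-epi-15-deacetyl-11,12-dihydro-34 as its 15-O-tert-butyldimethylsilyl 10-O-triethylsilyl ether
Product: 29 C9 ethylene ketal of 15-epi-15-deacetyl-11,12-dihydro-34 (15-exo alcohol)
Conditions: Bu4NF (4 equiv), THF, rt to 40 °C; aq. NH4Cl
Reagents that add atoms: none
Why: Fluoride cleaves both silyl ethers while ketal, lactone and alkene are stable; the two alcohols freed (secondary allylic and tertiary) differ enough for the next three steps.

Step 18
Reactants: 29 C9 ethylene ketal of 15-epi-15-deacetyl-11,12-dihydro-34 (15-exo alcohol)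
Product: 30 C9 ethylene ketal of 15-deacetoxy-15-oxo-11,12-dihydro-34
Conditions: Dess–Martin periodinane, NaHCO3, CH2Cl2, 0 °C
Reagents that add atoms: none
Why: Dess–Martin oxidation of the secondary allylic alcohol to the α-methylene cyclopentanone under buffered, non-nucleophilic conditions; the tertiary alcohol cannot be oxidised.

Step 19
Reactants: 30 C9 ethylene ketal of 15-deacetoxy-15-oxo-11,12-dihydro-34
Product: 31 C9 ethylene ketal of 15-deacetyl-11,12-dihydro-34 (15-endo alcohol)
Conditions: NaBH4, CeCl3·7H2O, MeOH, -78 °C
Reagents that add atoms: none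
Why: Luche reduction gives 1,2-addition to the enone; hydride should come from the exo face (the side of C14), away from the C9 dioxolane and the axial C11–H, to give the endo alcohol of the target. The masked C9 cannot compete.

Step 20
Reactants: 31 C9 ethylene ketal of 15-deacetyl-11,12-dihydro-34 (15-endo alcohol)
Product: 32 C9 ethylene ketal of 11,12-dihydro-34
Conditions: Ac2O, pyridine, DMAP (cat.), CH2Cl2, 0 °C to rt
Reagents that add atoms: acetic anhydride, CC(=O)OC(C)=O
Why: Acylation of the secondary alcohol; the tertiary C10 hydroxyl, flanked by the ring fusion, should not be acetylated under these mild conditions.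

Step 21
Reactants: 32 C9 ethylene ketal of 11,12-dihydro-34
Product: 33 11,12-dihydro-34
Conditions: TsOH·H2O (0.2 equiv), acetone/H2O (10:1), rt
Reagents that add atoms: water, O
Why: Acid-catalysed ketal hydrolysis in wet acetone frees the C9 ketone; acetate, lactone and tertiary alcohol tolerate catalytic sulfonic acid at room temperature.

Step 22
Reactants: 33 11,12-dihydro-34
Product: 34 15-acetoxy-10-hydroxy-9-oxo-9,10-seco-ent-kaura-11,16-dien-19-oic acid 19,6-lactone (CNP0172716.1)
Conditions: IBX (2.5 equiv), DMSO, 70 °C
Reagents that add atoms: none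
Why: IBX dehydrogenation of a ketone to the enone; C8 is quaternary, so only C11 can enolise and the double bond can only form at C11–C12. A metal-free oxidant avoids ionising the allylic acetate.

## Compound list

1 | 3-(trimethylsilyl)prop-2-ynal | C[Si](C)(C)C#CC=O | starting material
2 | 1-methoxy-1-(trimethylsilyloxy)ethene | C=C(OC)O[Si](C)(C)C | starting material
3 | methyl (3R)-3-(trimethylsilyloxy)-5-(trimethylsilyl)pent-4-ynoate | COC(=O)C[C@@H](O[Si](C)(C)C)C#C[Si](C)(C)C | intermediate
4 | methyl (3R)-3-hydroxy-5-(trimethylsilyl)pent-4-ynoate | COC(=O)C[C@@H](O)C#C[Si](C)(C)C | intermediate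
5 | methyl (3R)-3-(tert-butyldimethylsilyloxy)-5-(trimethylsilyl)pent-4-ynoate | COC(=O)C[C@@H](O[Si](C)(C)C(C)(C)C)C#C[Si](C)(C)C | intermediate
6 | pent-4-enoyl chloride | C=CCCC(Cl)=O | starting material
7 | lithium enolate of 5 | [Li]OC(OC)=C[C@@H](O[Si](C)(C)C(C)(C)C)C#C[Si](C)(C)C | intermediate
8 | methyl 2-[(1R)-1-(tert-butyldimethylsilyloxy)-3-(trimethylsilyl)prop-2-yn-1-yl]-3-oxohept-6-enoate (C2 epimers) | C=CCCC(=O)C(C(=O)OC)[C@H](C#C[Si](C)(C)C)O[Si](C)(C)C(C)(C)C | intermediate
9 | methyl 2-[(1R)-1-(tert-butyldimethylsilyloxy)prop-2-yn-1-yl]-3-oxohept-6-enoate (C2 epimers) | C=CCCC(=O)C(C(=O)OC)[C@H](C#C)O[Si](C)(C)C(C)(C)C | intermediate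
10 | methyl (1R,5R,7S)-7-(tert-butyldimethylsilyloxy)-6-methylidene-2-oxobicyclo[3.2.1]octane-1-carboxylate (silyloxy exo, syn to the one-carbon bridge) | C=C1[C@@H]2CCC(=O)[C@@](C(=O)OC)(C2)[C@H]1O[Si](C)(C)C(C)(C)C | intermediate
11 | methyl 7'-(tert-butyldimethylsilyloxy)-6'-methylidenespiro[1,3-dioxolane-2,2'-bicyclo[3.2.1]octane]-1'-carboxylate (stereocentres as in 10) | C=C1[C@@H]2CCC3(OCCO3)[C@@](C(=O)OC)(C2)[C@H]1O[Si](C)(C)C(C)(C)C | intermediate
12 | [7'-(tert-butyldimethylsilyloxy)-6'-methylidenespiro[1,3-dioxolane-2,2'-bicyclo[3.2.1]octan]-1'-yl]methanol (stereocentres as in 10) | C=C1[C@@H]2CCC3(OCCO3)[C@@](CO)(C2)[C@H]1O[Si](C)(C)C(C)(C)C | intermediate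
13 | 7'-(tert-butyldimethylsilyloxy)-1'-(iodomethyl)-6'-methylidenespiro[1,3-dioxolane-2,2'-bicyclo[3.2.1]octane] (stereocentres as in 10) | C=C1[C@@H]2CCC3(OCCO3)[C@@](CI)(C2)[C@H]1O[Si](C)(C)C(C)(C)C | intermediate
14 | (5S)-5-[(1S,2R,5S)-2-isopropyl-5-methylcyclohexyloxy]furan-2(5H)-one | CC(C)[C@H]1CC[C@H](C)C[C@@H]1O[C@H]2OC(=O)C=C2 | starting material
15 | (5S)-5-[(1S,2R,5S)-menthyloxy]-4-(prop-1-en-2-yl)oxolan-2-one (4,5-trans) | CC(C)[C@H]1CC[C@H](C)C[C@@H]1O[C@H]2OC(=O)C[C@@H]2C(C)=C | intermediate
16 | lithium enolate of 15 | CC(C)[C@H]1CC[C@H](C)C[C@@H]1O[C@H]2OC(O[Li])=C[C@@H]2C(C)=C | intermediate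
17 | (5S)-3-(but-3-en-1-yl)-5-[(1S,2R,5S)-menthyloxy]-4-(prop-1-en-2-yl)oxolan-2-one (3,4-trans, 4,5-trans) | CC(C)[C@H]1CC[C@H](C)C[C@@H]1O[C@H]2OC(=O)[C@@H](CCC=C)[C@@H]2C(C)=C | intermediate
18 | lithium enolate of 17 | CC(C)[C@H]1CC[C@H](C)C[C@@H]1O[C@H]2OC(O[Li])=C(CCC=C)[C@@H]2C(C)=C | intermediate
19 | (5S)-3-(but-3-en-1-yl)-3-methyl-5-[(1S,2R,5S)-menthyloxy]-4-(prop-1-en-2-yl)oxolan-2-one (butenyl cis to isopropenyl, isopropenyl trans to menthyloxy) | CC(C)[C@H]1CC[C@H](C)C[C@@H]1O[C@H]2OC(=O)[C@](C)(CCC=C)[C@@H]2C(C)=C | intermediate
20 | (3S)-3-[(1S,2R,5S)-menthyloxy]-4,7a-dimethyl-3a,6,7,7a-tetrahydro-2-benzofuran-1(3H)-one (cis-fused, menthyloxy trans to C4) | CC(C)[C@H]1CC[C@H](C)C[C@@H]1O[C@H]2OC(=O)[C@]3(C)CCC=C(C)[C@H]23 | intermediate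
21 | (3S)-4-hydroxy-3-[(1S,2R,5S)-menthyloxy]-4,7a-dimethylhexahydro-2-benzofuran-1(3H)-one (cis-fused, hydroxyl trans to the lactone ring) | CC(C)[C@H]1CC[C@H](C)C[C@@H]1O[C@H]2OC(=O)[C@]3(C)CCC[C@@](C)(O)[C@H]23 | intermediate
22 | 3,4-dihydroxy-4,7a-dimethylhexahydro-2-benzofuran-1(3H)-one (C3 anomers, other centres as in 21) | OC1OC(=O)[C@]2(C)CCC[C@@](C)(O)[C@H]12 | intermediate
23 | 4,7a-dimethyl-3,4-bis(triethylsilyloxy)hexahydro-2-benzofuran-1(3H)-one (C3 anomers) | CC[Si](CC)(CC)OC1OC(=O)[C@]2(C)CCC[C@@](C)(O[Si](CC)(CC)CC)[C@H]12 | intermediate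
24 | 3-hydroxy-4,7a-dimethyl-4-(triethylsilyloxy)hexahydro-2-benzofuran-1(3H)-one (C3 anomers) | OC1OC(=O)[C@]2(C)CCC[C@@](C)(O[Si](CC)(CC)CC)[C@H]12 | intermediate
25 | alkyllithium from 13 ([7'-(tert-butyldimethylsilyloxy)-6'-methylidenespiro[1,3-dioxolane-2,2'-bicyclo[3.2.1]octan]-1'-yl]methyllithium) | C=C1[C@@H]2CCC3(OCCO3)[C@@](C[Li])(C2)[C@H]1O[Si](C)(C)C(C)(C)C | intermediate
26 | bromomagnesium 2-formyl-1,3-dimethyl-3-(triethylsilyloxy)cyclohexane-1-carboxylate (open form of 24, formyl cis to carboxylate and trans to silyloxy) | Br[Mg]OC(=O)[C@]1(C)CCC[C@@](C)(O[Si](CC)(CC)CC)[C@@H]1C=O | intermediate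
27 | lithium alkoxide and bromomagnesium carboxylate of the open C6 hydroxy acid (adduct of 25 and 26) | C=C1[C@@H]2CCC3(OCCO3)[C@@](C[C@@H](O[Li])[C@@H]4[C@@](C)(CCC[C@@]4(C)O[Si](CC)(CC)CC)C(=O)O[Mg]Br)(C2)[C@H]1O[Si](C)(C)C(C)(C)C | intermediate
28 | C9 ethylene ketal of 15-epi-15-deacetyl-11,12-dihydro-34, 15-O-tert-butyldimethylsilyl and 10-O-triethylsilyl ether | C=C1[C@@H]2CCC3(OCCO3)[C@@](C[C@H]4OC(=O)[C@]5(C)CCC[C@@](C)(O[Si](CC)(CC)CC)[C@H]45)(C2)[C@H]1O[Si](C)(C)C(C)(C)C | intermediate
29 | C9 ethylene ketal of 15-epi-15-deacetyl-11,12-dihydro-34 (15-exo alcohol, 10-hydroxyl free) | C=C1[C@@H]2CCC3(OCCO3)[C@@](C[C@H]4OC(=O)[C@]5(C)CCC[C@@](C)(O)[C@H]45)(C2)[C@H]1O | intermediate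
30 | C9 ethylene ketal of 15-deacetoxy-15-oxo-11,12-dihydro-34 (16-methylidene 15-ketone) | C=C1[C@@H]2CCC3(OCCO3)[C@@](C[C@H]4OC(=O)[C@]5(C)CCC[C@@](C)(O)[C@H]45)(C2)C1=O | intermediate
31 | C9 ethylene ketal of 15-deacetyl-11,12-dihydro-34 (15-endo alcohol) | C=C1[C@@H]2CCC3(OCCO3)[C@@](C[C@H]4OC(=O)[C@]5(C)CCC[C@@](C)(O)[C@H]45)(C2)[C@@H]1O | intermediate
32 | C9 ethylene ketal of 11,12-dihydro-34 | C=C1[C@@H]2CCC3(OCCO3)[C@@](C[C@H]4OC(=O)[C@]5(C)CCC[C@@](C)(O)[C@H]45)(C2)[C@@H]1OC(C)=O | intermediate
33 | 11,12-dihydro-34 (15-acetoxy-10-hydroxy-9-oxo-9,10-seco-ent-kaur-16-en-19-oic acid 19,6-lactone) | C=C1[C@@H]2CCC(=O)[C@@](C[C@H]3OC(=O)[C@]4(C)CCC[C@@](C)(O)[C@H]34)(C2)[C@@H]1OC(C)=O | intermediate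
34 | 15-acetoxy-10-hydroxy-9-oxo-9,10-seco-ent-kaura-11,16-dien-19-oic acid 19,6-lactone (CNP0172716.1) | C=C1[C@@H]2C=CC(=O)[C@@](C[C@H]3OC(=O)[C@]4(C)CCC[C@@](C)(O)[C@H]34)(C2)[C@@H]1OC(C)=O | target

## Step count and least certain steps

Total step count: 22. Longest linear sequence: 15 steps (steps 1 to 8, then 16 to 22); the ring A branch (steps 9 to 15) joins at step 16.

Key step (step 5). The most likely failure is loss of facial discrimination in the first ring closure. The relay rests on one acyclic centre and enolisation of the hindered β-keto ester needs warming, so the C8-epimeric series (mirror-image bicycle, silyloxy endo) may form alongside; the C13 radical may also be oxidised before it reaches the alkyne. The fallback replaces the stoichiometric oxidation by a low-temperature iodine-atom-transfer chain. It sets out from 9, which is iodinated at C8 with N-iodosuccinimide in THF to give methyl 2-iodo-2-[1-(tert-butyldimethylsilyloxy)prop-2-yn-1-yl]-3-oxohept-6-enoate F1. Et3B/O2 at -78 °C then starts the same 6-endo/5-exo-dig sequence, ended by iodine transfer, to give methyl 7-(tert-butyldimethylsilyloxy)-6-(iodomethylidene)-2-oxobicyclo[3.2.1]octane-1-carboxylate F2. Bu3SnH with Et3B removes the vinylic iodine, and the sequence comes back to the route at 10.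

Fragment coupling (step 16). The most likely failure is poor facial selectivity at C6, since an unchelated approach or one directed by the C10 oxygen would give the C6 epimer; deprotonation of the hindered aldehyde at C5 by the basic organolithium is the second risk. The fallback makes the aldehyde carbon a cyclic electrophile that is open only on its convex face and uses a non-basic nucleophile. It sets out from 24 and 13. Compound 24 is acetylated (Ac2O, pyridine) to 3-acetoxy-4,7a-dimethyl-4-(triethylsilyloxy)hexahydro-2-benzofuran-1(3H)-one F3. Compound 13 is converted by t-BuLi and then ZnBr2 into the alkylzinc bromide [7'-(tert-butyldimethylsilyloxy)-6'-methylidenespiro[1,3-dioxolane-2,2'-bicyclo[3.2.1]octan]-1'-yl]methylzinc bromide F4. Me3SiOTf at -78 °C ionises the acetate to the acyloxycarbenium ion, which the zinc reagent should alkylate anti to C10; this comes back to the route at 28.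

Hydration (step 13). The most likely failure is poor facial selectivity when O2 captures the nearly planar C10 radical. The fallback is polar and stereospecific. It sets out from 20: m-CPBA should epoxidise the convex face to give the 1,10-epoxide (3S)-4,5-epoxy-3-[(1S,2R,5S)-menthyloxy]-4,7a-dimethylhexahydro-2-benzofuran-1(3H)-one F5. PhSeNa opens it at the less substituted C1 (trans-diaxial) to the hydroxy selenide (3S)-4-hydroxy-3-[(1S,2R,5S)-menthyloxy]-4,7a-dimethyl-5-(phenylselanyl)hexahydro-2-benzofuran-1(3H)-one F6. Bu3SnH/AIBN removes the selenium, and the sequence comes back at 21.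

Acylation (step 3). The most likely failure is loss of silanolate from enolate 7 (β-elimination) or over-acylation by the acid chloride. The fallback changes the C8–C9 bond formation to an aldol addition followed by oxidation. It sets out from 5: its enolate 7 is treated with pent-4-enal at -78 °C to give methyl 2-[(1R)-1-(tert-butyldimethylsilyloxy)-3-(trimethylsilyl)prop-2-yn-1-yl]-3-hydroxyhept-6-enoate F7 as a diastereomer mixture, and Dess–Martin periodinane oxidises the new carbinol, which comes back at 8.

Dehydrogenation (step 22). The most likely failure is slow enolisation of the hindered ketone at the temperature IBX needs, with oxidation at the allylic positions as competitor. The fallback is a two-stage Saegusa–Ito sequence. It sets out from 33: Me3SiOTf/Et3N gives the silyl enol ether that is also silylated at the C10 oxygen, the 9-(trimethylsilyloxy)-9(11)-ene 10-O-trimethylsilyl ether of 33 F8. Pd(OAc)2 in MeCN converts it into the 10-O-trimethylsilyl ether of 34 F9, and dilute HCl removes the remaining silyl group, which comes back at 34.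

## Further compounds

F1 | step 5 | methyl 2-iodo-2-[1-(tert-butyldimethylsilyloxy)prop-2-yn-1-yl]-3-oxohept-6-enoate (C15 configured as in 9) | C=CCCC(=O)C(I)(C(=O)OC)[C@H](C#C)O[Si](C)(C)C(C)(C)C
F2 | step 5 | methyl 7-(tert-butyldimethylsilyloxy)-6-(iodomethylidene)-2-oxobicyclo[3.2.1]octane-1-carboxylate (stereocentres as in 10, alkene isomers) | IC=C1[C@@H]2CCC(=O)[C@@](C(=O)OC)(C2)[C@H]1O[Si](C)(C)C(C)(C)C
F3 | step 16 | 3-acetoxy-4,7a-dimethyl-4-(triethylsilyloxy)hexahydro-2-benzofuran-1(3H)-one (C3 anomers) | CC(=O)OC1OC(=O)[C@]2(C)CCC[C@@](C)(O[Si](CC)(CC)CC)[C@H]12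
F4 | step 16 | [7'-(tert-butyldimethylsilyloxy)-6'-methylidenespiro[1,3-dioxolane-2,2'-bicyclo[3.2.1]octan]-1'-yl]methylzinc bromide | C=C1[C@@H]2CCC3(OCCO3)[C@@](C[Zn]Br)(C2)[C@H]1O[Si](C)(C)C(C)(C)C
F5 | step 13 | (3S)-4,5-epoxy-3-[(1S,2R,5S)-menthyloxy]-4,7a-dimethylhexahydro-2-benzofuran-1(3H)-one (epoxide trans to the lactone ring) | CC(C)[C@H]1CC[C@H](C)C[C@@H]1O[C@H]2OC(=O)[C@]3(C)CC[C@H]4O[C@@]4(C)[C@H]23
F6 | step 13 | (3S)-4-hydroxy-3-[(1S,2R,5S)-menthyloxy]-4,7a-dimethyl-5-(phenylselanyl)hexahydro-2-benzofuran-1(3H)-one (selenide trans to hydroxyl) | CC(C)[C@H]1CC[C@H](C)C[C@@H]1O[C@H]2OC(=O)[C@]3(C)CC[C@H]([Se]c4ccccc4)[C@@](C)(O)[C@H]23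
F7 | step 3 | methyl 2-[(1R)-1-(tert-butyldimethylsilyloxy)-3-(trimethylsilyl)prop-2-yn-1-yl]-3-hydroxyhept-6-enoate (diastereomers at C2 and C3) | C=CCCC(O)C(C(=O)OC)[C@H](C#C[Si](C)(C)C)O[Si](C)(C)C(C)(C)C
F8 | step 22 | 9-(trimethylsilyloxy)-9(11)-ene 10-O-trimethylsilyl ether of 33 | C=C1[C@@H]2CC=C(O[Si](C)(C)C)[C@@](C[C@H]3OC(=O)[C@]4(C)CCC[C@@](C)(O[Si](C)(C)C)[C@H]34)(C2)[C@@H]1OC(C)=O
F9 | step 22 | 10-O-trimethylsilyl ether of 34 | C=C1[C@@H]2C=CC(=O)[C@@](C[C@H]3OC(=O)[C@]4(C)CCC[C@@](C)(O[Si](C)(C)C)[C@H]34)(C2)[C@@H]1OC(C)=O
A1 | alternative 1 | 15-deacetoxy-34 (10-hydroxy-9-oxo-9,10-seco-ent-kaura-11,16-dien-19-oic acid 19,6-lactone) | C=C1[C@@H]2C=CC(=O)[C@@](C[C@H]3OC(=O)[C@]4(C)CCC[C@@](C)(O)[C@H]34)(C2)C1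
A2 | alternative 2 | 2-[4-(tert-butyldiphenylsilyloxy)-1-(4-methoxybenzyloxy)butyl]-1,3-dimethyl-3-(trimethylsilyloxy)cyclohex-4-ene-1-carboxylic acid | OC(=O)[C@]1(C)CC=C[C@@](C)(O[Si](C)(C)C)[C@@H]1[C@H](OCc1ccc(OC)cc1)CCCO[Si](c1ccccc1)(c1ccccc1)C(C)(C)C
A3 | alternative 3 | Diels–Alder adduct: cyclohex-3-ene-1-carbaldehyde with C8 lactonylmethyl, C9 tert-butyldimethylsilyloxy and C13 (trimethylsilyl)ethynyl groups, lactone as its 10-O-trimethylsilyl ether | C[Si](C)(C)C#C[C@@H]1C=C[C@H](O[Si](C)(C)C(C)(C)C)[C@@](C[C@H]2OC(=O)[C@]3(C)CCC[C@@](C)(O[Si](C)(C)C)[C@H]23)(C1)C=O
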